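## The problem

The target is a germacranolide: a ten-membered carbocycle (C1–C10) with a 1(10)Z and a 4E trisubstituted alkene, trans-fused at C6/C7 to an α-methyl-γ-butyrolactone (O–C6, C7, C11, C12), with allylic acetates on C3 and C9. Five stereocentres have to be set (3S, 6S, 7S, 9R, 11R). C7 and C11 are contiguous and can be made together; C7 can then direct C6; C6 can reach C3 only by relay across the C4=C5 alkene; C9 is remote from all of them. The C13 methyl is cis to the C8 branch on the lactone, the less stable arrangement, so C11 can epimerise under base once the lactone exists. Both acetates are allylic, the C3 acetate becomes β to any carbonyl placed at C1, and the 1,5-diene in a strained ring invites transannular and sigmatropic side reactions. The ring is therefore best closed late, under neutral conditions, with both alkene geometries already fixed. The enabling feature is that O3 and O6 stand 1,4 across the C4=C5 alkene while the C12 carboxyl can reach C6 through a five-membered ring. The C3–O/C6–O pair is thus the imprint of a 1,4-dioxygenation of a C3=C4–C5=C6 diene in which the carboxylic acid is one of the two oxygen nucleophiles.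

## Retrosynthesis

Germacrane numbering is used throughout (C14 is the methyl on C10, C15 the methyl on C4).

**24 to 23.** The C9 acetate is taken off first, which exposes the allylic alcohol 23. This is the retron of a carbonyl addition, and the acetylation of 23 asks nothing of the rest of the molecule.

**23 to 22 (C9–C10).** Cutting C9–C10 opens the ten-membered ring to the Z-alkenyl iodide aldehyde 22. This cut is preferred to a ring-closing olefination at C1=C10, which could not guarantee the Z-trisubstituted geometry. It is also preferred to cuts at C2–C3 or C5–C6, which would break the 1,4-dioxygen pattern. The forward step is a chromium/nickel-mediated alkenyl addition, which is neutral, spares lactone and acetates, and retains the alkene geometry made in the open chain. It must close a strained ring and set C9.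

**22 to 17 (terminus adjustments).** The C9 aldehyde of 22 goes back through alcohol 21 to the TBS ether 20. The iodoalkene of 20 goes back to the C1 aldehyde 19, the alcohol 18 and the PMB ether 17. Two orthogonal ethers let the two chain ends be addressed one after the other. 17 already carries the lactone, the C3 acetate and four of the five stereocentres.

**17 to 15 (C6–O, C3–O and the lactone ring).** Both C–O bonds and the lactone are removed in one move to give the E,E-dienoic acid 15. Stepwise alternatives (halolactonisation then allylic substitution, or epoxidation then opening) need more steps and separate stereocontrol at C3. The oxidative palladium manifold delivers the acetate that the target needs and relays C6 to C3 through the metal. The precursor is much simpler: acyclic, two stereocentres, no ring. The forward reaction must give the trans lactone, 1,4 rather than 1,2 addition, and syn addition across the diene.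

**15 to 12 to 10 (C7–C11).** The anti C7/C11 pair flanked by a carboxyl and an E-alkene is the retron of an ester-enolate [3,3] shift. Cutting C7–C11 leads to the propionate 12 of the bis-allylic alcohol 10, esterified with 11. One carbinol stereocentre (C5) then pays for both C7 and C11 and for the 5E geometry. The forward step must choose the disubstituted allyl arm over the trisubstituted one.

**10 to 5 and 7 (C5–C6).** The bis-allylic carbinol is cut at C5–C6 into enal 5 and the E-alkenylzinc 9 derived from alkyne 7 through alkenylborane 8. A catalytic asymmetric addition sets the single stereocentre that everything else derives from.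

**5 to 3 and 4; 3 to 2 to 1; 7 to 6.** The E-enal 5 is the Wittig product of aldehyde 3 and the stabilised ylide 4, which fixes the 3E geometry. 3 comes from diol 1 through mono-ether 2, and 7 is the silyl ether of alkynol 6.

## Roads not taken

**Alternative 1:** The cut is the C1=C10 alkene, made by Ramberg–Bäcklund contraction of the eleven-membered sulfone A1. α-Halogenation and 1,3-elimination give an episulfone that loses SO2 to furnish the ten-membered lactol ether A2.
- Merits: the ring is first closed at the easier eleven-membered size through carbon–sulfur bonds, and the alkene and the ten-membered ring then appear together. In ring formation this road is probably more reliable than closing 22 to 23.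
- Weak points: the hydroxide conditions rule out the acetates and the lactone, so A2 carries a silyl ether and a lactol ether that must later be exchanged and oxidised. The carbanion at C10 sits β to the C9 oxygen and can eliminate it. Halogenation must discriminate C1 from the tertiary C10. The Z geometry of a trisubstituted alkene from an episulfone in a medium ring is not secured. C3, C6 and C9 each need their own stereocontrolled step, because the 1,4-dioxygen pattern is not used.
- Comparison: the chosen plan sets against the better ring closure a Z geometry fixed in the open chain, neutral late-stage conditions, and the delivery of lactone and C3 acetate at their final oxidation level in one step.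

**Alternative 2:** The cut is C6–C7, made by anionic oxy-Cope rearrangement of the potassium alkoxide of the divinyl cyclohexenol A3. C4–C9 breaks, and the six-membered ring expands by four atoms to the cyclodecadienone A4.
- Merits: this is the strongest answer to the ten-membered ring. No macrocyclisation entropy is paid. The 1(10)Z alkene is inherited from the cyclohexene. The 4E alkene and the C6/C7 relationship follow from a chair transition state. Here it is better than the chosen plan.
- Weak points: A3 has a quaternary C4, a tertiary carbinol and an enol-ether arm, and has to be built with trans control. The C3 oxygen must be installed on the chiral-pool ring. A4 still needs stereoselective reduction at C9, removal of two PMB ethers, oxidation of C12, lactonisation and two acetylations. C11 sits on a side arm with no control element.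
- Comparison: the chosen plan sets against the superior ring construction a shorter post-cyclisation sequence, fully acyclic stereocontrol of C7/C11, and a key step that installs C3 and C6 together.

**Alternative 3:** The cut is C7–C8, made by intramolecular Michael addition of the β-keto ester enolate of A5 to its α-methylbutenolide. This closes the ten-membered ring to A6 and sets C11 on protonation.
- Merits: C6 comes from the chiral pool, addition anti to the C6 side chain gives the trans lactone, and the ring-forming bond uses a soft stabilised nucleophile under simple carbonate base. It avoids the excess CrCl2 of the chosen ring closure and is more convergent.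
- Weak points: a ten-membered ring from a reversible Michael addition onto a β-substituted, α-methylated acceptor competes with oligomerisation and retro-addition. The butenolide γ-proton at C6 is acidic, which threatens the only imported stereocentre. The target needs the less stable C11 epimer, which the equilibrating base would erode. The Z-enone can isomerise. Decarboxylation, C9 reduction with stereocontrol and protecting-group exchange still follow A6.
- Comparison: the chosen plan sets against the cheaper ring closure an irreversible, chemoselective ring closure and a C11 centre fixed by the Claisen step before any base-sensitive lactone exists.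

Key step: step 8

Remark: the facial sense of (+)-MIB in step 5 is assigned by analogy with the Si-face preference of (−)-MIB in alkylzinc additions; Re-face delivery is what the route requires.

## Route

Step 1
Reactants: 1 propane-1,3-diol
Product: 2 3-[(4-methoxybenzyl)oxy]propan-1-ol
Conditions: NaH (1 equiv), diol in excess, THF/DMF, 0 °C; PMBCl, Bu4NI (cat.), rt
Reagents that add atoms: 4-methoxybenzyl chloride, COc1ccc(CCl)cc1
Why: Williamson etherification; the two hydroxyls are equivalent, so one equivalent of base with excess diol should give mainly the mono-ether.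

Step 2
Reactants: 2 3-[(4-methoxybenzyl)oxy]propan-1-ol
Product: 3 3-[(4-methoxybenzyl)oxy]propanal
Conditions: TEMPO (cat.), PhI(OAc)2, CH2Cl2, rt
Reagents that add atoms: none
Why: Oxoammonium (TEMPO) oxidation stops at the aldehyde and is neutral enough that the β-alkoxy aldehyde should not eliminate.

Step 3
Reactants: 3 3-[(4-methoxybenzyl)oxy]propanal; 4 2-(triphenylphosphoranylidene)propanal
Product: 5 (E)-5-[(4-methoxybenzyl)oxy]-2-methylpent-2-enal
Conditions: toluene, 90 °C
Reagents that add atoms: none
Why: Wittig olefination with a formyl-stabilised ylide, which gives the E-trisubstituted enal under thermodynamic control and so fixes the C3=C4 geometry.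

Step 4
Reactants: 6 but-3-yn-1-ol
Product: 7 (but-3-yn-1-yloxy)(tert-butyl)dimethylsilane
Conditions: TBSCl, imidazole, CH2Cl2, 0 °C to rt
Reagents that add atoms: tert-butyldimethylsilyl chloride, CC(C)(C)[Si](C)(C)Cl
Why: Standard silylation of a primary alcohol.

Step 5
Reactants: 7 (but-3-yn-1-yloxy)(tert-butyl)dimethylsilane; 5 (E)-5-[(4-methoxybenzyl)oxy]-2-methylpent-2-enal
Product: 10 (3E,5R,6E)-9-(tert-butyldimethylsilyloxy)-1-[(4-methoxybenzyl)oxy]-4-methylnona-3,6-dien-5-ol, via alkenyldicyclohexylborane 8 (not isolated), via alkenyl(methyl)zinc 9 (not isolated)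
Conditions: Cy2BH, toluene, 0 °C to rt; Me2Zn, −78 °C; (+)-MIB (5 mol%), then 5, −30 to 0 °C; aq. NH4Cl
Reagents that add atoms: none
Why: Syn hydroboration gives the E-alkenylborane, boron-to-zinc exchange gives the alkenylzinc, and amino-alcohol-catalysed asymmetric 1,2-addition to the enal follows. The ligand is chosen to deliver the alkenyl group to the Re face of the aldehyde, which sets 5R.

Step 6
Reactants: 10 (3E,5R,6E)-9-(tert-butyldimethylsilyloxy)-1-[(4-methoxybenzyl)oxy]-4-methylnona-3,6-dien-5-ol; 11 propionyl chloride
Product: 12 (3E,5R,6E)-9-(tert-butyldimethylsilyloxy)-1-[(4-methoxybenzyl)oxy]-4-methylnona-3,6-dien-5-yl propionate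
Conditions: pyridine, DMAP (cat.), CH2Cl2, 0 °C
Reagents that add atoms: none
Why: Base-mediated O-acylation; acid-free conditions avoid ionisation of the bis-allylic ester.

Step 7
Reactants: 12 (3E,5R,6E)-9-(tert-butyldimethylsilyloxy)-1-[(4-methoxybenzyl)oxy]-4-methylnona-3,6-dien-5-yl propionate
Product: 15 (2R,3R,4E,6E)-3-[2-(tert-butyldimethylsilyloxy)ethyl]-9-[(4-methoxybenzyl)oxy]-2,6-dimethylnona-4,6-dienoic acid, via silyl ketene acetal 13 (not isolated), via trimethylsilyl ester 14 (not isolated)
Conditions: LiN(i-Pr)2, THF, −78 °C; TMSCl/Et3N, −78 °C to rt; aq. citric acid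
Reagents that add atoms: none
Why: Ireland–Claisen rearrangement: kinetic enolisation in THF gives the E-silyl ketene acetal 13, which rearranges through a chair with the C5 dienyl group equatorial; this transfers 5R to 7R,11R (2,3-anti, acid numbering 2R,3R) and creates the 5E alkene. The shift is expected through the disubstituted C6=C7 arm, because the path through C3=C4 would press the C15 methyl on the internal allyl carbon against both flanking substituents in the chair.

Step 8
Reactants: 15 (2R,3R,4E,6E)-3-[2-(tert-butyldimethylsilyloxy)ethyl]-9-[(4-methoxybenzyl)oxy]-2,6-dimethylnona-4,6-dienoic acid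
Product: 17 (3R,4S,5S)-5-{(1E,3S)-3-acetoxy-5-[(4-methoxybenzyl)oxy]-2-methylpent-1-en-1-yl}-4-[2-(tert-butyldimethylsilyloxy)ethyl]-3-methyldihydrofuran-2(3H)-one, via π-allylpalladium chloride 16 (not isolated)
Conditions: Pd(OAc)2 (5 mol%), p-benzoquinone (2 equiv), LiOAc (3 equiv), LiCl (0.2 equiv), acetone/AcOH 4:1, 20 °C
Reagents that add atoms: acetic acid, CC(=O)O; lithium acetate (acetate source), [Li+].CC(=O)[O-]
Why: This is a palladium-catalysed oxidative 1,4-acetoxylactonisation of a conjugated diene, the intramolecular-carboxylate variant of diene 1,4-diacetoxylation, a known reaction type for 4,6-dienoic acids. Divalent palladium binds the s-trans diene and the C12 carboxylate attacks C6 anti to the metal in a 5-exo-trig closure, which forms the γ-lactone and the syn,syn π-allyl complex 16 over C3–C5. With chloride on palladium, cis-migration of acetate is suppressed, so acetate attacks from outside, again anti to the metal, at C3, the allyl terminus remote from the lactone; benzoquinone then returns zerovalent palladium to the divalent state. C6 is set by C7 and C11: closure on the other alkene face would place the C5, C8 and C13 substituents all cis on the forming five-membered ring, so the trans C6/C7 lactone is expected. C3 is set by relay from C6 through the metal, because both oxygens enter anti to palladium on the same face of the diene, which corresponds to 3S,6S. The 4E geometry is inherited from the syn,syn allyl geometry of the E,E-diene. The step needs trans-lactone formation, 1,4 over 1,2 addition and overall syn addition; these are secured by the two existing stereocentres, by the steric difference of the allyl termini and by the catalytic chloride, while the acetate buffer should keep the TBS and PMB ethers intact.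

Step 9
Reactants: 17 (3R,4S,5S)-5-{(1E,3S)-3-acetoxy-5-[(4-methoxybenzyl)oxy]-2-methylpent-1-en-1-yl}-4-[2-(tert-butyldimethylsilyloxy)ethyl]-3-methyldihydrofuran-2(3H)-one
Product: 18 (3R,4S,5S)-5-[(1E,3S)-3-acetoxy-5-hydroxy-2-methylpent-1-en-1-yl]-4-[2-(tert-butyldimethylsilyloxy)ethyl]-3-methyldihydrofuran-2(3H)-one
Conditions: DDQ, CH2Cl2/pH 7 buffer, 0 °C
Reagents that add atoms: none
Why: Oxidative cleavage of the PMB ether; the conjugated diene is already consumed, and the buffer spares the silyl ether and limits 1,3-acetyl migration to the new alcohol.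

Step 10
Reactants: 18 (3R,4S,5S)-5-[(1E,3S)-3-acetoxy-5-hydroxy-2-methylpent-1-en-1-yl]-4-[2-(tert-butyldimethylsilyloxy)ethyl]-3-methyldihydrofuran-2(3H)-one
Product: 19 (3R,4S,5S)-5-[(1E,3S)-3-acetoxy-2-methyl-5-oxopent-1-en-1-yl]-4-[2-(tert-butyldimethylsilyloxy)ethyl]-3-methyldihydrofuran-2(3H)-one
Conditions: Dess–Martin periodinane, NaHCO3, CH2Cl2, 0 °C to rt
Reagents that add atoms: none
Why: Buffered hypervalent-iodine oxidation is non-basic; the β-acetoxy aldehyde is used directly without chromatography.

Step 11
Reactants: 19 (3R,4S,5S)-5-[(1E,3S)-3-acetoxy-2-methyl-5-oxopent-1-en-1-yl]-4-[2-(tert-butyldimethylsilyloxy)ethyl]-3-methyldihydrofuran-2(3H)-one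
Product: 20 (3R,4S,5S)-5-[(1E,3S,5Z)-3-acetoxy-6-iodo-2-methylhepta-1,5-dien-1-yl]-4-[2-(tert-butyldimethylsilyloxy)ethyl]-3-methyldihydrofuran-2(3H)-one
Conditions: EtPPh3I, n-BuLi, THF, rt; I2, −78 °C; NaN(SiMe3)2, −78 to −20 °C; then 19, −78 °C
Reagents that add atoms: ethyltriphenylphosphonium iodide, CC[P+](c1ccccc1)(c1ccccc1)c1ccccc1.[I-]; iodine, II
Why: Stork–Zhao-type Wittig olefination: the α-iodoethylidene ylide adds under kinetic control through the oxaphosphetane that places iodine cis to the chain, giving the Z-2-iodoalkene. Addition at −78 °C without excess base should outpace E1cB loss of the C3 acetate.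

Step 12
Reactants: 20 (3R,4S,5S)-5-[(1E,3S,5Z)-3-acetoxy-6-iodo-2-methylhepta-1,5-dien-1-yl]-4-[2-(tert-butyldimethylsilyloxy)ethyl]-3-methyldihydrofuran-2(3H)-one
Product: 21 (3R,4S,5S)-5-[(1E,3S,5Z)-3-acetoxy-6-iodo-2-methylhepta-1,5-dien-1-yl]-4-(2-hydroxyethyl)-3-methyldihydrofuran-2(3H)-one
Conditions: HF·pyridine, pyridine, THF, 0 °C to rt
Reagents that add atoms: none
Why: Buffered fluoride desilylation of a primary TBS ether; it avoids basic fluoride, which could epimerise C11 or move the acetate.

Step 13
Reactants: 21 (3R,4S,5S)-5-[(1E,3S,5Z)-3-acetoxy-6-iodo-2-methylhepta-1,5-dien-1-yl]-4-(2-hydroxyethyl)-3-methyldihydrofuran-2(3H)-one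
Product: 22 (3R,4S,5S)-5-[(1E,3S,5Z)-3-acetoxy-6-iodo-2-methylhepta-1,5-dien-1-yl]-3-methyl-4-(2-oxoethyl)dihydrofuran-2(3H)-one
Conditions: Dess–Martin periodinane, NaHCO3, CH2Cl2, 0 °C to rt
Reagents that add atoms: none
Why: Neutral oxidation to the C9 aldehyde; no β-leaving group is present at this end.

Step 14
Reactants: 22 (3R,4S,5S)-5-[(1E,3S,5Z)-3-acetoxy-6-iodo-2-methylhepta-1,5-dien-1-yl]-3-methyl-4-(2-oxoethyl)dihydrofuran-2(3H)-one
Product: 23 (1(10)Z,3S,4E,6S,7S,9R,11R)-3-acetoxy-9-hydroxygermacra-1(10),4-dien-12,6-olide
Conditions: CrCl2 (10 equiv), NiCl2 (0.1 equiv), degassed DMSO, 0.003 M, slow addition, rt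
Reagents that add atoms: none
Why: Nozaki–Hiyama–Kishi cyclisation: the alkenyl iodide adds oxidatively to zerovalent nickel, transmetalates to trivalent chromium with retention of the Z geometry and adds only to the aldehyde, leaving lactone and acetates untouched. High dilution favours ring closure; C9 is set under substrate control by the folded transition state of the forming ring, a modest 9R preference is hoped for, and the epimer is corrected as described under the risks.

Step 15
Reactants: 23 (1(10)Z,3S,4E,6S,7S,9R,11R)-3-acetoxy-9-hydroxygermacra-1(10),4-dien-12,6-olide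
Product: 24 (1(10)Z,3S,4E,6S,7S,9R,11R)-3,9-diacetoxygermacra-1(10),4-dien-12,6-olide
Conditions: Ac2O, pyridine, DMAP (cat.), CH2Cl2, 0 °C to rt
Reagents that add atoms: acetic anhydride, CC(=O)OC(C)=O
Why: Mild acylation of the secondary allylic alcohol; amine base at low temperature should not epimerise C11.

## Compound list

1 | propane-1,3-diol | OCCCO | starting material
2 | 3-[(4-methoxybenzyl)oxy]propan-1-ol | COc1ccc(COCCCO)cc1 | intermediate
3 | 3-[(4-methoxybenzyl)oxy]propanal | COc1ccc(COCCC=O)cc1 | intermediate
4 | 2-(triphenylphosphoranylidene)propanal | CC(C=O)=P(c1ccccc1)(c1ccccc1)c1ccccc1 | starting material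
5 | (E)-5-[(4-methoxybenzyl)oxy]-2-methylpent-2-enal | COc1ccc(COCC/C=C(\C)C=O)cc1 | intermediate
6 | but-3-yn-1-ol | C#CCCO | starting material
7 | (but-3-yn-1-yloxy)(tert-butyl)dimethylsilane | C#CCCO[Si](C)(C)C(C)(C)C | intermediate
8 | (E)-[4-(tert-butyldimethylsilyloxy)but-1-en-1-yl]dicyclohexylborane | CC(C)(C)[Si](C)(C)OCC/C=C/B(C1CCCCC1)C1CCCCC1 | intermediate (not isolated)
9 | (E)-[4-(tert-butyldimethylsilyloxy)but-1-en-1-yl](methyl)zinc | C[Zn]/C=C/CCO[Si](C)(C)C(C)(C)C | intermediate (not isolated)
10 | (3E,5R,6E)-9-(tert-butyldimethylsilyloxy)-1-[(4-methoxybenzyl)oxy]-4-methylnona-3,6-dien-5-ol | COc1ccc(COCC/C=C(\C)[C@H](O)/C=C/CCO[Si](C)(C)C(C)(C)C)cc1 | intermediate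
11 | propionyl chloride | CCC(=O)Cl | starting material
12 | (3E,5R,6E)-9-(tert-butyldimethylsilyloxy)-1-[(4-methoxybenzyl)oxy]-4-methylnona-3,6-dien-5-yl propionate | COc1ccc(COCC/C=C(\C)[C@H](OC(=O)CC)/C=C/CCO[Si](C)(C)C(C)(C)C)cc1 | intermediate
13 | (E)-O-trimethylsilyl ketene acetal of 12 (methyl cis to the allylic oxygen) | C/C=C(\O[C@H](/C=C/CCO[Si](C)(C)C(C)(C)C)/C(C)=C/CCOCc1ccc(OC)cc1)O[Si](C)(C)C | intermediate (not isolated)
14 | trimethylsilyl ester of 15 | C[Si](C)(C)OC(=O)[C@H](C)[C@H](CCO[Si](C)(C)C(C)(C)C)/C=C/C(C)=C/CCOCc1ccc(OC)cc1 | intermediate (not isolated)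
15 | (2R,3R,4E,6E)-3-[2-(tert-butyldimethylsilyloxy)ethyl]-9-[(4-methoxybenzyl)oxy]-2,6-dimethylnona-4,6-dienoic acid | OC(=O)[C@H](C)[C@H](CCO[Si](C)(C)C(C)(C)C)/C=C/C(C)=C/CCOCc1ccc(OC)cc1 | intermediate
16 | chloro(η3-allyl)palladium complex over C3–C5 of the lactone, drawn in its C5-bound form | Cl[Pd][C@@H]([C@H]1OC(=O)[C@H](C)[C@@H]1CCO[Si](C)(C)C(C)(C)C)/C(C)=C/CCOCc1ccc(OC)cc1 | intermediate (not isolated)
17 | (3R,4S,5S)-5-{(1E,3S)-3-acetoxy-5-[(4-methoxybenzyl)oxy]-2-methylpent-1-en-1-yl}-4-[2-(tert-butyldimethylsilyloxy)ethyl]-3-methyldihydrofuran-2(3H)-one | CC(=O)O[C@@H](CCOCc1ccc(OC)cc1)/C(C)=C/[C@H]1OC(=O)[C@H](C)[C@@H]1CCO[Si](C)(C)C(C)(C)C | intermediate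
18 | (3R,4S,5S)-5-[(1E,3S)-3-acetoxy-5-hydroxy-2-methylpent-1-en-1-yl]-4-[2-(tert-butyldimethylsilyloxy)ethyl]-3-methyldihydrofuran-2(3H)-one | CC(=O)O[C@@H](CCO)/C(C)=C/[C@H]1OC(=O)[C@H](C)[C@@H]1CCO[Si](C)(C)C(C)(C)C | intermediate
19 | (3R,4S,5S)-5-[(1E,3S)-3-acetoxy-2-methyl-5-oxopent-1-en-1-yl]-4-[2-(tert-butyldimethylsilyloxy)ethyl]-3-methyldihydrofuran-2(3H)-one | CC(=O)O[C@@H](CC=O)/C(C)=C/[C@H]1OC(=O)[C@H](C)[C@@H]1CCO[Si](C)(C)C(C)(C)C | intermediate
20 | (3R,4S,5S)-5-[(1E,3S,5Z)-3-acetoxy-6-iodo-2-methylhepta-1,5-dien-1-yl]-4-[2-(tert-butyldimethylsilyloxy)ethyl]-3-methyldihydrofuran-2(3H)-one | CC(=O)O[C@@H](C/C=C(/C)I)/C(C)=C/[C@H]1OC(=O)[C@H](C)[C@@H]1CCO[Si](C)(C)C(C)(C)C | intermediate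
21 | (3R,4S,5S)-5-[(1E,3S,5Z)-3-acetoxy-6-iodo-2-methylhepta-1,5-dien-1-yl]-4-(2-hydroxyethyl)-3-methyldihydrofuran-2(3H)-one | CC(=O)O[C@@H](C/C=C(/C)I)/C(C)=C/[C@H]1OC(=O)[C@H](C)[C@@H]1CCO | intermediate
22 | (3R,4S,5S)-5-[(1E,3S,5Z)-3-acetoxy-6-iodo-2-methylhepta-1,5-dien-1-yl]-3-methyl-4-(2-oxoethyl)dihydrofuran-2(3H)-one | CC(=O)O[C@@H](C/C=C(/C)I)/C(C)=C/[C@H]1OC(=O)[C@H](C)[C@@H]1CC=O | intermediate
23 | (1(10)Z,3S,4E,6S,7S,9R,11R)-3-acetoxy-9-hydroxygermacra-1(10),4-dien-12,6-olide | CC(=O)O[C@H]1C/C=C(/C)[C@H](O)C[C@@H]2[C@@H](/C=C/1C)OC(=O)[C@@H]2C | intermediate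
24 | (1(10)Z,3S,4E,6S,7S,9R,11R)-3,9-diacetoxygermacra-1(10),4-dien-12,6-olide | CC(=O)O[C@H]1C/C=C(/C)[C@H](OC(C)=O)C[C@@H]2[C@@H](/C=C/1C)OC(=O)[C@@H]2C | target

## Step count and risks

Total: 15 steps. Longest linear sequence: 14 steps (1 to 24 through steps 1–3 and 5–15); step 4 is the one-step branch.

**Step 8 (key step).** Three processes threaten it. Loss of 1,4-syn control, through cis-migration of acetate from palladium or π–σ–π isomerisation of the acyclic allyl complex, would erode C3 and the 4E geometry. Acetate attack at C5 would give the 1,2-adduct. Slow turnover of the hindered 4-methyl diene would leave time for acidolysis of the silyl ether. The fallback keeps the same C6–O and C3–O bonds and the same ring but moves to the zerovalent-palladium manifold. Setting out from 15, Shi-type dioxirane epoxidation (KHSO5, buffered, with the ketone enantiomer that delivers oxygen to the required face) of the more electron-rich C3=C4 alkene should give the vinyl epoxide acid F1. Pd(PPh3)4 in THF would then ionise the epoxide with inversion, and the carboxylate would attack C6 anti to the metal. This net 1,4-syn opening should give the hydroxy lactone F2, and acetylation (Ac2O, pyridine) returns to the route at 17.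

**Step 14.** Ring closure may be slow against ring strain, so intermolecular coupling or reduction of the alkenyl iodide can compete. Facial selectivity at the C9 aldehyde may be poor, because nothing but the ring fold controls it. The fallback replaces substrate control by reagent control. Setting out from the crude cyclisation product, 23 together with its C9 epimer F3, Dess–Martin oxidation would give the macrocyclic enone F4. Corey–Bakshi–Shibata reduction with the (S)-oxazaborolidine and catecholborane at low temperature, with the α-branched alkenyl group as the large substituent, should then deliver the 9R alcohol and come back at 23.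

**Step 11.** Deprotonation of the β-acetoxy aldehyde by the basic ylide, with E1cB loss of the C3 acetate to a dienal, may compete with carbonyl addition, and Z-selectivity may be incomplete. The fallback avoids a basic ylide. Setting out from 19, Ramirez olefination (CBr4, PPh3, zinc dust) should give the 1,1-dibromoalkene F5. Palladium-catalysed trans-selective monomethylation (Me2Zn, PdCl2(DPEphos), 0 °C, kept cold to spare the C3 allylic acetate) should give the Z-bromoalkene F6. Desilylation (HF·pyridine) to the bromo alcohol F7 and oxidation to the bromo aldehyde F8 follow. Chromium/nickel cyclisation of the bromide (CrCl2, NiCl2, DMF, 50 °C) then returns to the route at 23.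

**Step 7.** The [3,3] shift may proceed in part through the trisubstituted C3=C4 arm, giving the regioisomeric dienoic acid, and incomplete control of enolate geometry would erode the anti relationship. The fallback builds C7 and C11 by conjugate addition and alkylation on a six-membered lactone instead of a sigmatropic shift. Setting out from 5, Takai–Utimoto boron olefination (CrCl2, Cl2CHB(pin), LiI) should give the E,E-dienyl boronate F9. Hayashi–Miyaura addition to 5,6-dihydro-2H-pyran-2-one (Rh(acac)(C2H4)2 with the BINAP enantiomer that gives the 4S adduct) should give lactone F10. Enolate methylation (LiN(i-Pr)2, MeI, −78 °C) anti to the dienyl group should give the trans lactone F11. LiOH opens it to the hydroxy acid F12, handled as its lithium salt. Silylation (TBSCl, imidazole) gives the silyl ether silyl ester F13, and mild methanolysis of the silyl ester (K2CO3, MeOH/H2O) returns to the route at 15.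

## Further compounds

F1 | step 8 | (2R,3R,4E)-3-[2-(tert-butyldimethylsilyloxy)ethyl]-5-[(2S,3S)-3-{2-[(4-methoxybenzyl)oxy]ethyl}-2-methyloxiran-2-yl]-2-methylpent-4-enoic acid | OC(=O)[C@H](C)[C@H](CCO[Si](C)(C)C(C)(C)C)/C=C/[C@]1(C)O[C@H]1CCOCc1ccc(OC)cc1
F2 | step 8 | (3R,4S,5S)-4-[2-(tert-butyldimethylsilyloxy)ethyl]-5-{(1E,3S)-3-hydroxy-5-[(4-methoxybenzyl)oxy]-2-methylpent-1-en-1-yl}-3-methyldihydrofuran-2(3H)-one | O[C@@H](CCOCc1ccc(OC)cc1)/C(C)=C/[C@H]1OC(=O)[C@H](C)[C@@H]1CCO[Si](C)(C)C(C)(C)C
F3 | step 14 | (1(10)Z,3S,4E,6S,7S,9S,11R)-3-acetoxy-9-hydroxygermacra-1(10),4-dien-12,6-olide (C9 epimer of 23) | CC(=O)O[C@H]1C/C=C(/C)[C@@H](O)C[C@@H]2[C@@H](/C=C/1C)OC(=O)[C@@H]2C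
F4 | step 14 | (1(10)Z,3S,4E,6S,7S,11R)-3-acetoxy-9-oxogermacra-1(10),4-dien-12,6-olide | CC(=O)O[C@H]1C/C=C(/C)C(=O)C[C@@H]2[C@@H](/C=C/1C)OC(=O)[C@@H]2C
F5 | step 11 | (3R,4S,5S)-5-[(1E,3S)-3-acetoxy-6,6-dibromo-2-methylhexa-1,5-dien-1-yl]-4-[2-(tert-butyldimethylsilyloxy)ethyl]-3-methyldihydrofuran-2(3H)-one | CC(=O)O[C@@H](CC=C(Br)Br)/C(C)=C/[C@H]1OC(=O)[C@H](C)[C@@H]1CCO[Si](C)(C)C(C)(C)C
F6 | step 11 | (3R,4S,5S)-5-[(1E,3S,5Z)-3-acetoxy-6-bromo-2-methylhepta-1,5-dien-1-yl]-4-[2-(tert-butyldimethylsilyloxy)ethyl]-3-methyldihydrofuran-2(3H)-one | CC(=O)O[C@@H](C/C=C(/C)Br)/C(C)=C/[C@H]1OC(=O)[C@H](C)[C@@H]1CCO[Si](C)(C)C(C)(C)C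
F7 | step 11 | (3R,4S,5S)-5-[(1E,3S,5Z)-3-acetoxy-6-bromo-2-methylhepta-1,5-dien-1-yl]-4-(2-hydroxyethyl)-3-methyldihydrofuran-2(3H)-one | CC(=O)O[C@@H](C/C=C(/C)Br)/C(C)=C/[C@H]1OC(=O)[C@H](C)[C@@H]1CCO
F8 | step 11 | (3R,4S,5S)-5-[(1E,3S,5Z)-3-acetoxy-6-bromo-2-methylhepta-1,5-dien-1-yl]-3-methyl-4-(2-oxoethyl)dihydrofuran-2(3H)-one | CC(=O)O[C@@H](C/C=C(/C)Br)/C(C)=C/[C@H]1OC(=O)[C@H](C)[C@@H]1CC=O
F9 | step 7 | 2-{(1E,3E)-6-[(4-methoxybenzyl)oxy]-3-methylhexa-1,3-dien-1-yl}-4,4,5,5-tetramethyl-1,3,2-dioxaborolane | CC1(C)OB(/C=C/C(C)=C/CCOCc2ccc(OC)cc2)OC1(C)C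
F10 | step 7 | (S)-4-{(1E,3E)-6-[(4-methoxybenzyl)oxy]-3-methylhexa-1,3-dien-1-yl}tetrahydro-2H-pyran-2-one | O=C1OCC[C@H](/C=C/C(C)=C/CCOCc2ccc(OC)cc2)C1
F11 | step 7 | (3R,4R)-4-{(1E,3E)-6-[(4-methoxybenzyl)oxy]-3-methylhexa-1,3-dien-1-yl}-3-methyltetrahydro-2H-pyran-2-one | O=C1OCC[C@H](/C=C/C(C)=C/CCOCc2ccc(OC)cc2)[C@H]1C
F12 | step 7 | (2R,3R,4E,6E)-3-(2-hydroxyethyl)-9-[(4-methoxybenzyl)oxy]-2,6-dimethylnona-4,6-dienoic acid | OC(=O)[C@H](C)[C@H](CCO)/C=C/C(C)=C/CCOCc1ccc(OC)cc1
F13 | step 7 | tert-butyldimethylsilyl ester of 15 | CC(C)(C)[Si](C)(C)OC(=O)[C@H](C)[C@H](CCO[Si](C)(C)C(C)(C)C)/C=C/C(C)=C/CCOCc1ccc(OC)cc1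
A1 | alternative 1 | eleven-membered cyclic sulfone with sulfur between C1 and C10 (C10 epimers; C3 TBS ether; C9 alcohol; lactol methyl ether) | CC(C)(C)[Si](C)(C)O[C@H]1CCS(=O)(=O)C(C)[C@H](O)C[C@@H]2[C@@H](/C=C/1C)OC(OC)[C@@H]2C
A2 | alternative 1 | 1(10)Z,4E ten-membered lactol methyl ether with C3 TBS ether and free C9 alcohol | CC(C)(C)[Si](C)(C)O[C@H]1C/C=C(/C)[C@H](O)C[C@@H]2[C@@H](/C=C/1C)OC(OC)[C@@H]2C
A3 | alternative 2 | trans-1,2-dialkenylcyclohex-2-enol with the C7=C8 arm on the C9 carbinol and the E-2-(PMB-oxy)vinyl arm on quaternary C4 (diastereomer that a chair transition state maps onto A4) | CC(C)(C)[Si](C)(C)O[C@H]1CC=C(C)[C@@](O)(/C=C/[C@@H](C)COCc2ccc(OC)cc2)[C@]1(C)/C=C/OCc1ccc(OC)cc1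
A4 | alternative 2 | ten-membered 1(10)Z,4E-dien-9-one with C6 and C12 PMB ethers and C3 TBS ether | CC(C)(C)[Si](C)(C)O[C@H]1C/C=C(/C)C(=O)C[C@H]([C@@H](/C=C/1C)OCc1ccc(OC)cc1)[C@@H](C)COCc1ccc(OC)cc1
A5 | alternative 3 | acyclic β-keto allyl ester (C8–C10, 1(10)Z) tethered through C1–C5 to the C6-substituted α-methylbutenolide | C=CCOC(=O)CC(=O)/C(C)=C\C[C@H](O[Si](C)(C)C(C)(C)C)/C(C)=C/[C@H]1OC(=O)C(C)=C1
A6 | alternative 3 | 9-oxo macrocyclic trans-lactone with C8 allyl ester (C8 epimers) | C=CCOC(=O)C1C(=O)/C(C)=C\C[C@H](O[Si](C)(C)C(C)(C)C)/C(C)=C/[C@H]2OC(=O)[C@H](C)[C@H]12
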